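**Retrosynthetic overview**

1. Target (upper unit: rings A, B, C; lower unit: rings D, E, F) ⇐ global hydrogenolysis ⇐ esterification of the upper 3-OH ⇐ benzyl-protected dimer 22, which already carries the lower gallate and a blocking bromine at C8 of ring D.
2. 22 ⇐ ring C is closed last through the C3–C4 bond: the seven-membered lactol 18 (a 1,4-benzodioxepin-3-ol in which C4 is still bound to the C3 oxygen) is ionised to a C4 diarylmethylium ion plus a C3 aldehyde, the cation is reduced by SmI2 and C4 adds to C3; the ring oxygen is excised and the ring contracts from seven to six.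
3. Enabling feature: C4 is a diarylmethine carbon flanked by ring A and ring D, each with oxygen at both ortho positions and the para position; its cation forms with one equivalent of silyl triflate and is reduced far more easily than the C3 aldehyde, O1–C2 is the tether, and the C2 stereocenter directs C3 and C4.
4. 18 ⇐ oxidative cleavage of the vinyl group of diarylmethanol 15 ⇐ addition of the C6 arylmagnesium of ring D (from (−)-epicatechin; rings D, E, F bought intact) to ring A aldehyde 13, which fixes the 4→6 linkage.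
5. 13 ⇐ iridium-catalysed asymmetric allylic etherification (forms O1–C2, sets C2) of ring A phenol 12 (from 2,4,6-trihydroxybenzaldehyde) with ring B cinnamyl carbonate 10 (from caffeic acid).

Key step: step 12

Assumption: the (Sa,Sc,Sc) antipode of the phosphoramidite ligand is taken as the one that gives the S ether 13; if the sense of induction is the opposite, the mirror-image ligand is used and nothing else changes.

**Route**

Step 1
Reactants: 1 (−)-epicatechin
Product: 2 5,7,3',4'-tetra-O-benzyl-(−)-epicatechin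
Conditions: BnBr (4.4 equiv), K2CO3, DMF, 0 °C to rt
Reagents that add atoms: benzyl bromide, BrCc1ccccc1
Why: Williamson ether synthesis on the four phenols only (K2CO3 does not deprotonate the secondary alcohol), no stereocenter being touched.

Step 2
Reactants: 2 5,7,3',4'-tetra-O-benzyl-(−)-epicatechin
Product: 3 8-bromo-5,7,3',4'-tetra-O-benzyl-(−)-epicatechin
Conditions: NBS (1.0 equiv), CH2Cl2, −78 °C to rt
Reagents that add atoms: N-bromosuccinimide, O=C1CCC(=O)N1Br
Why: Electrophilic aromatic bromination, for which C8 is the more reactive of the two free positions of the 5,7-dialkoxy ring, so one equivalent of NBS installs the blocking bromine there and leaves C6 free.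

Step 3
Reactants: 3 8-bromo-5,7,3',4'-tetra-O-benzyl-(−)-epicatechin; 4 3,4,5-tris(benzyloxy)benzoic acid
Product: 5 8-bromo-5,7,3',4'-tetra-O-benzyl-(−)-epicatechin 3-O-[3,4,5-tris(benzyloxy)benzoate]
Conditions: DCC, DMAP, CH2Cl2, rt
Reagents that add atoms: none
Why: Steglich esterification of the secondary 3-OH with retention, since the C3–O bond is not broken.

Step 4
Reactants: 5 8-bromo-5,7,3',4'-tetra-O-benzyl-(−)-epicatechin 3-O-[3,4,5-tris(benzyloxy)benzoate]
Product: 6 8-bromo-6-iodo-5,7,3',4'-tetra-O-benzyl-(−)-epicatechin 3-O-[3,4,5-tris(benzyloxy)benzoate]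
Conditions: NIS (1.1 equiv), CF3CO2H (cat.), CH2Cl2–MeCN, 0 °C
Reagents that add atoms: N-iodosuccinimide, O=C1CCC(=O)N1I
Why: Electrophilic aromatic iodination at C6, the only position left on the trioxygenated ring and far more electron-rich than any position of the catechol or galloyl rings.

Step 5
Reactants: 7 caffeic acid
Product: 8 benzyl (E)-3-[3,4-bis(benzyloxy)phenyl]prop-2-enoate
Conditions: BnBr (3.3 equiv), K2CO3, DMF, 60 °C
Reagents that add atoms: benzyl bromide, BrCc1ccccc1
Why: Williamson ether synthesis together with O-alkylation of the carboxylate, the E alkene being untouched.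

Step 6
Reactants: 8 benzyl (E)-3-[3,4-bis(benzyloxy)phenyl]prop-2-enoate
Product: 9 (E)-3-[3,4-bis(benzyloxy)phenyl]prop-2-en-1-ol
Conditions: i-Bu2AlH (2.5 equiv), CH2Cl2, −78 °C; aq. potassium sodium tartrate
Reagents that add atoms: none
Why: 1,2-Reduction of the α,β-unsaturated ester to the allylic alcohol by i-Bu2AlH at low temperature, which leaves the E alkene in place.

Step 7
Reactants: 9 (E)-3-[3,4-bis(benzyloxy)phenyl]prop-2-en-1-ol
Product: 10 (E)-3-[3,4-bis(benzyloxy)phenyl]prop-2-en-1-yl methyl carbonate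
Conditions: ClCO2Me, pyridine, CH2Cl2, 0 °C
Reagents that add atoms: methyl chloroformate, COC(=O)Cl
Why: O-Acylation of the primary allylic alcohol with a chloroformate gives the linear carbonate needed as allyl donor.

Step 8
Reactants: 11 2,4,6-trihydroxybenzaldehyde
Product: 12 4,6-bis(benzyloxy)-2-hydroxybenzaldehyde
Conditions: BnBr (2.0 equiv), K2CO3, DMF, rt
Reagents that add atoms: benzyl bromide, BrCc1ccccc1
Why: Regioselective Williamson ether synthesis, in which the para OH and one ortho OH are alkylated while the last ortho OH, hydrogen-bonded to the formyl group, stays free.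

Step 9
Reactants: 12 4,6-bis(benzyloxy)-2-hydroxybenzaldehyde; 10 (E)-3-[3,4-bis(benzyloxy)phenyl]prop-2-en-1-yl methyl carbonate
Product: 13 2,4-bis(benzyloxy)-6-{[(1S)-1-[3,4-bis(benzyloxy)phenyl]prop-2-en-1-yl]oxy}benzaldehyde
Conditions: 12, LiN(SiMe3)2 (1.0 equiv), THF, 0 °C; then 10, [Ir(cod)Cl]2 (2 mol%), (Sa,Sc,Sc)-O,O'-(1,1'-binaphthyl-2,2'-diyl)-N,N-bis(1-phenylethyl)phosphoramidite (4 mol%), THF, 50 °C
Reagents that add atoms: none
Why: Iridium-catalysed asymmetric allylic etherification, in which the aryloxide attacks the aryl-substituted terminus of the allyl–iridium intermediate (branched product) and the phosphoramidite ligand sets the new C2 stereocenter as S.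

Step 10
Reactants: 6 8-bromo-6-iodo-5,7,3',4'-tetra-O-benzyl-(−)-epicatechin 3-O-[3,4,5-tris(benzyloxy)benzoate]; 13 2,4-bis(benzyloxy)-6-{[(1S)-1-[3,4-bis(benzyloxy)phenyl]prop-2-en-1-yl]oxy}benzaldehyde
Product: 15 diarylmethanol joining ring A to C6 of ring D (both carbinol epimers), via C6 arylmagnesium chloride 14 (not isolated)
Conditions: 6, i-PrMgCl·LiCl (1.05 equiv), THF, −40 °C; then 13, −40 to 0 °C; aq. NH4Cl
Reagents that add atoms: none
Why: Iodine–magnesium exchange, selective for C–I over C–Br and compatible with the ester at low temperature, followed by 1,2-addition of the aryl Grignard reagent to the aldehyde, fixes the bond from C4 to C6 of ring D; the new carbinol center forms unselectively, which is harmless because it becomes a planar cation in step 12.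

Step 11
Reactants: 15 diarylmethanol joining ring A to C6 of ring D
Product: 18 seven-membered lactol (C3/C5 epimer mixture of the 1,4-benzodioxepin-3-ol), via triol 16 (not isolated), via open-chain hydroxy aldehyde 17 (not isolated)
Conditions: OsO4 (2 mol%), NaIO4 (4 equiv), 2,6-lutidine, dioxane–H2O 3:1, rt
Reagents that add atoms: osmium tetroxide, O=[Os](=O)(=O)=O; sodium periodate, [Na+].[O-]I(=O)(=O)=O; water, O
Why: Lemieux–Johnson oxidation (catalytic dihydroxylation by OsO4, then glycol cleavage by periodate) of the only alkene gives the C3 aldehyde, which the neighbouring diarylmethanol traps as a seven-membered lactol that shields the epimerisable C2 center.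

Step 12
Reactants: 18 seven-membered lactol
Product: 22 benzyl-protected dimer having the upper 3-OH free, via O-trimethylsilyl lactol 19 (not isolated), via diarylmethylium triflate 20 (not isolated), via benzhydrylsamarium diiodide 21 (not isolated)
Conditions: Me3SiNMe2, CH2Cl2, rt, then evaporate; Me3SiOTf (1.05 equiv), THF, −78 °C; SmI2 (2.5 equiv, THF), −78 to −40 °C; aq. NaHCO3
Reagents that add atoms: none
Why: Proposed new method: O-silylation followed by Me3SiOTf ionises the doubly benzylic C–O bond of the lactol to the C4 diarylmethylium ion and the free C3 aldehyde (the excised ring oxygen leaves as hexamethyldisiloxane, so no proton source is formed), two single-electron transfers from SmI2 convert the cation into a benzhydrylsamarium, and this adds to the aldehyde, the closest known reaction types being the samarium Barbier cyclisation of benzylic halides onto aldehydes and the SmI2 reduction of stabilised carbenium ions. Ring C closes by 6-exo-trig attack of C4 on the C3 carbonyl group, which contracts the seven-membered acetal ring to the six-membered pyran. The new C3 stereocenter is controlled by C2: with the ring B aryl equatorial in the half-chair transition state, trivalent samarium chelated between the carbonyl oxygen and O1 holds the developing C3–O bond axial, hence cis to the aryl group (2,3-cis). The new C4 stereocenter is controlled by peri strain with the C5 benzyloxy group of ring A, which forces the ring D aryl pseudoaxial and anti to the C3–O bond (3,4-trans, 4β). The step needs chemoselective reduction of the cation in the presence of the α-aryloxy aldehyde, whose ketyl would expel the ring A aryloxide; the six alkoxy groups on rings A and D make the cation reducible by SmI2 at −78 °C without HMPA, conditions under which aliphatic aldehydes, the aryl bromide and the gallate ester are not reduced.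

Step 13
Reactants: 22 benzyl-protected dimer having the upper 3-OH free; 4 3,4,5-tris(benzyloxy)benzoic acid
Product: 23 benzyl-protected, C8-brominated procyanidin B-5 3,3'-di-O-gallate
Conditions: DCC, DMAP, CH2Cl2, rt
Reagents that add atoms: none
Why: Steglich esterification of the axial secondary 3-OH with retention; DMAP catalysis copes with the hindrance from the flanking aryl groups.

Step 14
Reactants: 23 benzyl-protected, C8-brominated procyanidin B-5 3,3'-di-O-gallate
Product: 24 procyanidin B-5 3,3'-di-O-gallate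
Conditions: H2 (1 atm), Pd(OH)2/C, Et3N, THF–MeOH–H2O, rt
Reagents that add atoms: none
Why: Hydrogenolysis of all fourteen benzyl ethers together with hydrodebromination at C8 of ring D (Et3N takes up HBr) under conditions that leave the esters, the interflavan bond and the benzylic C2–O1 bonds intact.

**Compound list**

1 | (−)-epicatechin, (2R,3R)-2-(3,4-dihydroxyphenyl)chroman-3,5,7-triol | O[C@@H]1Cc2c(O)cc(O)cc2O[C@@H]1c1ccc(O)c(O)c1 | starting material

2 | 5,7,3',4'-tetra-O-benzyl-(−)-epicatechin, (2R,3R) | O[C@@H]1Cc2c(OCc3ccccc3)cc(OCc3ccccc3)cc2O[C@@H]1c1ccc(OCc2ccccc2)c(OCc2ccccc2)c1 | intermediate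

3 | 8-bromo-5,7,3',4'-tetra-O-benzyl-(−)-epicatechin, (2R,3R) | O[C@@H]1Cc2c(OCc3ccccc3)cc(OCc3ccccc3)c(Br)c2O[C@@H]1c1ccc(OCc2ccccc2)c(OCc2ccccc2)c1 | intermediate

4 | 3,4,5-tris(benzyloxy)benzoic acid | OC(=O)c1cc(OCc2ccccc2)c(OCc2ccccc2)c(OCc2ccccc2)c1 | starting material

5 | 8-bromo-5,7,3',4'-tetra-O-benzyl-(−)-epicatechin 3-O-[3,4,5-tris(benzyloxy)benzoate], (2R,3R) | O=C(O[C@@H]1Cc2c(OCc3ccccc3)cc(OCc3ccccc3)c(Br)c2O[C@@H]1c1ccc(OCc2ccccc2)c(OCc2ccccc2)c1)c1cc(OCc2ccccc2)c(OCc2ccccc2)c(OCc2ccccc2)c1 | intermediate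

6 | 8-bromo-6-iodo-5,7,3',4'-tetra-O-benzyl-(−)-epicatechin 3-O-[3,4,5-tris(benzyloxy)benzoate], (2R,3R) | O=C(O[C@@H]1Cc2c(OCc3ccccc3)c(I)c(OCc3ccccc3)c(Br)c2O[C@@H]1c1ccc(OCc2ccccc2)c(OCc2ccccc2)c1)c1cc(OCc2ccccc2)c(OCc2ccccc2)c(OCc2ccccc2)c1 | intermediate

7 | caffeic acid, (E)-3-(3,4-dihydroxyphenyl)prop-2-enoic acid | OC(=O)/C=C/c1ccc(O)c(O)c1 | starting material

8 | benzyl (E)-3-[3,4-bis(benzyloxy)phenyl]prop-2-enoate | O=C(OCc1ccccc1)/C=C/c1ccc(OCc2ccccc2)c(OCc2ccccc2)c1 | intermediate

9 | (E)-3-[3,4-bis(benzyloxy)phenyl]prop-2-en-1-ol | OC/C=C/c1ccc(OCc2ccccc2)c(OCc2ccccc2)c1 | intermediate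

10 | (E)-3-[3,4-bis(benzyloxy)phenyl]prop-2-en-1-yl methyl carbonate | COC(=O)OC/C=C/c1ccc(OCc2ccccc2)c(OCc2ccccc2)c1 | intermediate

11 | 2,4,6-trihydroxybenzaldehyde | O=Cc1c(O)cc(O)cc1O | starting material

12 | 4,6-bis(benzyloxy)-2-hydroxybenzaldehyde | O=Cc1c(O)cc(OCc2ccccc2)cc1OCc1ccccc1 | intermediate

13 | 2,4-bis(benzyloxy)-6-{[(1S)-1-[3,4-bis(benzyloxy)phenyl]prop-2-en-1-yl]oxy}benzaldehyde | O=Cc1c(OCc2ccccc2)cc(OCc2ccccc2)cc1O[C@@H](C=C)c1ccc(OCc2ccccc2)c(OCc2ccccc2)c1 | intermediate

14 | C6 arylmagnesium chloride of 6 (iodine replaced by MgCl, LiCl complex; not isolated) | O=C(O[C@@H]1Cc2c(OCc3ccccc3)c([Mg]Cl)c(OCc3ccccc3)c(Br)c2O[C@@H]1c1ccc(OCc2ccccc2)c(OCc2ccccc2)c1)c1cc(OCc2ccccc2)c(OCc2ccccc2)c(OCc2ccccc2)c1 | intermediate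

15 | diarylmethanol: the carbinol carbon (future C4) carries ring A of 13 (with its (1S)-1-arylallyl ether) and C6 of ring D of 5; both carbinol epimers | OC(c2c(OCc4ccccc4)c(Br)c3c(c2OCc4ccccc4)C[C@@H](OC(=O)c2cc(OCc4ccccc4)c(OCc4ccccc4)c(OCc4ccccc4)c2)[C@@H](c2ccc(OCc4ccccc4)c(OCc4ccccc4)c2)O3)c2c(OCc4ccccc4)cc(OCc4ccccc4)cc2O[C@@H](C=C)c1ccc(OCc2ccccc2)c(OCc2ccccc2)c1 | intermediate

16 | triol from dihydroxylation of the vinyl group of 15: (1R)-1-aryl-1-aryloxypropane-2,3-diol unit, new carbinol unassigned (not isolated) | OC(c2c(OCc4ccccc4)c(Br)c3c(c2OCc4ccccc4)C[C@@H](OC(=O)c2cc(OCc4ccccc4)c(OCc4ccccc4)c(OCc4ccccc4)c2)[C@@H](c2ccc(OCc4ccccc4)c(OCc4ccccc4)c2)O3)c2c(OCc4ccccc4)cc(OCc4ccccc4)cc2O[C@@H](C(O)CO)c1ccc(OCc2ccccc2)c(OCc2ccccc2)c1 | intermediate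

17 | open-chain hydroxy aldehyde: (2R)-2-[3,4-bis(benzyloxy)phenyl]-2-(aryloxy)acetaldehyde with the diarylmethanol intact (not isolated) | OC(c2c(OCc4ccccc4)c(Br)c3c(c2OCc4ccccc4)C[C@@H](OC(=O)c2cc(OCc4ccccc4)c(OCc4ccccc4)c(OCc4ccccc4)c2)[C@@H](c2ccc(OCc4ccccc4)c(OCc4ccccc4)c2)O3)c2c(OCc4ccccc4)cc(OCc4ccccc4)cc2O[C@@H](C=O)c1ccc(OCc2ccccc2)c(OCc2ccccc2)c1 | intermediate

18 | lactol: (2R)-6,8-bis(benzyloxy)-2-[3,4-bis(benzyloxy)phenyl]-5-(C6 of ring D of 5)-2,3-dihydro-5H-1,4-benzodioxepin-3-ol, epimers at C3 and C5 | OC1OC(c2c(OCc4ccccc4)c(Br)c3c(c2OCc4ccccc4)C[C@@H](OC(=O)c2cc(OCc4ccccc4)c(OCc4ccccc4)c(OCc4ccccc4)c2)[C@@H](c2ccc(OCc4ccccc4)c(OCc4ccccc4)c2)O3)c2c(OCc4ccccc4)cc(OCc4ccccc4)cc2O[C@@H]1c1ccc(OCc2ccccc2)c(OCc2ccccc2)c1 | intermediate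

19 | 3-O-trimethylsilyl ether of lactol 18 (not isolated) | C[Si](C)(C)OC1OC(c2c(OCc4ccccc4)c(Br)c3c(c2OCc4ccccc4)C[C@@H](OC(=O)c2cc(OCc4ccccc4)c(OCc4ccccc4)c(OCc4ccccc4)c2)[C@@H](c2ccc(OCc4ccccc4)c(OCc4ccccc4)c2)O3)c2c(OCc4ccccc4)cc(OCc4ccccc4)cc2O[C@@H]1c1ccc(OCc2ccccc2)c(OCc2ccccc2)c1 | intermediate

20 | diarylmethylium trifluoromethanesulfonate: cationic CH between ring A and C6 of ring D, ring A carrying the (1R)-1-aryl-2-oxoethoxy group (not isolated) | [CH+](c2c(OCc4ccccc4)c(Br)c3c(c2OCc4ccccc4)C[C@@H](OC(=O)c2cc(OCc4ccccc4)c(OCc4ccccc4)c(OCc4ccccc4)c2)[C@@H](c2ccc(OCc4ccccc4)c(OCc4ccccc4)c2)O3)c2c(OCc4ccccc4)cc(OCc4ccccc4)cc2O[C@@H](C=O)c1ccc(OCc2ccccc2)c(OCc2ccccc2)c1.[O-]S(=O)(=O)C(F)(F)F | intermediate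

21 | benzhydrylsamarium diiodide (trivalent samarium on the future C4, aldehyde intact; not isolated) | I[Sm](I)C(c2c(OCc4ccccc4)c(Br)c3c(c2OCc4ccccc4)C[C@@H](OC(=O)c2cc(OCc4ccccc4)c(OCc4ccccc4)c(OCc4ccccc4)c2)[C@@H](c2ccc(OCc4ccccc4)c(OCc4ccccc4)c2)O3)c2c(OCc4ccccc4)cc(OCc4ccccc4)cc2O[C@@H](C=O)c1ccc(OCc2ccccc2)c(OCc2ccccc2)c1 | intermediate

22 | 5,7,3',4'-tetra-O-benzyl-epicatechin-(4β→6)-[8-bromo-5,7,3',4'-tetra-O-benzyl-epicatechin 3-O-tri-O-benzylgallate]; upper unit (2R,3R), 3-OH free, 2,3-cis, 3,4-trans | O[C@@H]1[C@@H](c2c(OCc4ccccc4)c(Br)c3c(c2OCc4ccccc4)C[C@@H](OC(=O)c2cc(OCc4ccccc4)c(OCc4ccccc4)c(OCc4ccccc4)c2)[C@@H](c2ccc(OCc4ccccc4)c(OCc4ccccc4)c2)O3)c2c(OCc4ccccc4)cc(OCc4ccccc4)cc2O[C@@H]1c1ccc(OCc2ccccc2)c(OCc2ccccc2)c1 | intermediate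

23 | compound 22 esterified at the upper 3-OH with 3,4,5-tris(benzyloxy)benzoic acid (fourteen benzyl ethers, bromine at C8 of ring D) | O=C(O[C@@H]1[C@@H](c2c(OCc4ccccc4)c(Br)c3c(c2OCc4ccccc4)C[C@@H](OC(=O)c2cc(OCc4ccccc4)c(OCc4ccccc4)c(OCc4ccccc4)c2)[C@@H](c2ccc(OCc4ccccc4)c(OCc4ccccc4)c2)O3)c2c(OCc4ccccc4)cc(OCc4ccccc4)cc2O[C@@H]1c1ccc(OCc2ccccc2)c(OCc2ccccc2)c1)c1cc(OCc2ccccc2)c(OCc2ccccc2)c(OCc2ccccc2)c1 | intermediate

24 | procyanidin B-5 3,3'-di-O-gallate, epicatechin 3-O-gallate-(4β→6)-epicatechin 3-O-gallate | O=C(O[C@@H]1[C@@H](c2c(O)cc3c(c2O)C[C@@H](OC(=O)c2cc(O)c(O)c(O)c2)[C@@H](c2ccc(O)c(O)c2)O3)c2c(O)cc(O)cc2O[C@@H]1c1ccc(O)c(O)c1)c1cc(O)c(O)c(O)c1 | target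

**Step count and risks**

Total step count: 14. Longest linear sequence: 9 steps (1, 2, 3, 4, 10, 11, 12, 13, 14; equally 5, 6, 7, 9, 10, 11, 12, 13, 14).

Steps most likely to fail:

Step 12. The aldehyde may be reduced to its ketyl with loss of the ring A aryloxide, the organosamarium may be protonated or may enolise the aldehyde (epimerisation at C2) before it cyclises, or facial control at C3 and C4 may be insufficient. The fallback forms the interflavan bond by known Lewis-acid coupling instead of the C3–C4 bond. Setting out from compound 2, oxidation at C4 with DDQ in the presence of ethylene glycol (CH2Cl2, rt) should give 5,7,3',4'-tetra-O-benzyl-4β-(2-hydroxyethoxy)-(−)-epicatechin F1. Activation of F1 with TiCl4 (CH2Cl2, −78 to 0 °C) in the presence of compound 5, whose C8 is blocked by bromine so that only C6 can react, should give compound 22 directly, the nucleophile entering anti to the 3-OH (4β). The route is rejoined at compound 22.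

Step 9. The electron-rich branched ether may re-ionise at iridium, which erodes the enantiomeric purity and leads to the linear ether, and the hydrogen-bonded, hindered aryloxide may attack slowly. The fallback builds the O1–C2 bond by epoxide opening. Setting out from compound 9, Sharpless asymmetric epoxidation (Ti(OiPr)4, L-(+)-diethyl tartrate, t-BuOOH, 4 Å molecular sieves, CH2Cl2, −20 °C) should give [(2S,3S)-3-[3,4-bis(benzyloxy)phenyl]oxiran-2-yl]methanol F2. Opening of F2 at the benzylic carbon by the phenoxide of compound 12 (Cs2CO3, DMF, 50 °C; SN2 with inversion) should give the (2S,3R)-3-aryloxy-3-arylpropane-1,2-diol F3. 1,1'-Thiocarbonyldiimidazole (THF, rt) should convert F3 into the cyclic thiocarbonate F4, and Corey–Winter olefination of F4 with 1,3-dimethyl-2-phenyl-1,3,2-diazaphospholidine (THF, 40 °C) should deliver compound 13, where the route is rejoined.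

Step 10. The doubly ortho-substituted arylmagnesium may add only sluggishly to the hindered, electron-rich aldehyde, so that protonation or attack on the gallate ester competes. The fallback uses electrophilic aromatic substitution instead of organometallic addition. Setting out from compound 5 (no iodination needed) and compound 13, Friedel–Crafts hydroxyalkylation of the free C6 position with the aldehyde activated by Me3SiOTf (CH2Cl2, −78 °C, kept cold because the 1-arylallyl ether is acid-labile) should give the hindered diarylmethylium ion. This ion cannot be arylated a second time and is quenched with aq. NaHCO3 to compound 15. No new compound is made on the way (F0), and the route is rejoined at compound 15.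

**Further compounds**

F1 | step 12 | 5,7,3',4'-tetra-O-benzyl-4β-(2-hydroxyethoxy)-(−)-epicatechin (4-substituent trans to the 3-OH) | O[C@@H]1[C@@H](OCCO)c2c(OCc3ccccc3)cc(OCc3ccccc3)cc2O[C@@H]1c1ccc(OCc2ccccc2)c(OCc2ccccc2)c1

F2 | step 9 | [(2S,3S)-3-[3,4-bis(benzyloxy)phenyl]oxiran-2-yl]methanol | OC[C@@H]1O[C@H]1c1ccc(OCc2ccccc2)c(OCc2ccccc2)c1

F3 | step 9 | 2,4-bis(benzyloxy)-6-{[(1R,2S)-1-[3,4-bis(benzyloxy)phenyl]-2,3-dihydroxypropyl]oxy}benzaldehyde | O=Cc1c(OCc2ccccc2)cc(OCc2ccccc2)cc1O[C@@H]([C@@H](O)CO)c1ccc(OCc2ccccc2)c(OCc2ccccc2)c1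

F4 | step 9 | cyclic thiocarbonate (2-thioxo-1,3-dioxolane) of the diol F3 | O=Cc1c(OCc2ccccc2)cc(OCc2ccccc2)cc1O[C@@H]([C@@H]1COC(=S)O1)c1ccc(OCc2ccccc2)c(OCc2ccccc2)c1

F0 | step 10 | none | none
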